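## Retrosynthetic overview

1. The target is reached from its C1 epimer, which comes from an 11‑acetoxy‑8‑propanoyloxyguai‑4‑ene by allylic C–H oxidation at C3 (late oxidation, as in the oxidase phase of terpene biosynthesis), followed by equilibration of C1.
2. The guai‑4‑ene comes from an (E,E)‑germacra‑1(10),4‑diene diester by transannular C1–C5 bond formation (the germacrene‑to‑guaiane cyclisation). It is run as a photoredox radical‑cation cycloisomerisation, so that C10 receives H and the C4=C5 alkene is regenerated in the same step.
3. The germacradiene diester comes from a cis‑8,11‑diol (lipase resolution installs the propanoate and the absolute configuration, then acetylation), which comes from germacrone by formal hydration of its enone and chelation‑controlled reduction.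
4. Ring order: the ten‑membered ring is bought (germacrone); the five‑ and seven‑membered rings form together in the single transannular step.

Numbering (germacrane/guaiane): ring carbons C1–C10; C11 is the carbinol carbon on C7 (methyls C12, C13); C14 is the methyl on C10; C15 is the methyl on C4. α/β refer to the usual guaiane drawing.

Assumptions: germacrone (crystalline main constituent of zdravets oil, sold by natural‑product suppliers) is taken as a cheap commercial starting material; the natural 1β‑H configuration (C2 and the C10 methyl trans) is taken to be the more stable C1 epimer of the enone.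

## Route

Step 1
Reactants: 1 germacrone [(3E,7E)-3,7-dimethyl-10-(propan-2-ylidene)cyclodeca-3,7-dien-1-one]; 2 hydrogen peroxide
Product: 3 rac-(1(10)E,4E)-7,11-epoxygermacra-1(10),4-dien-8-one
Conditions: 30% aq. H2O2 (3 equiv), NaOH (0.3 equiv), MeOH, 0 °C
Reagents that add atoms: hydrogen peroxide (2), OO
Why: Weitz–Scheffer nucleophilic epoxidation, in which hydroperoxide adds only to the electron‑poor isopropylidene enone (a pulegone‑type tetrasubstituted s‑cis enone) and leaves the two electron‑rich trisubstituted alkenes untouched; the new C7 stereocentre is racemic and is erased in step 2.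

Step 2
Reactants: 3 rac-(1(10)E,4E)-7,11-epoxygermacra-1(10),4-dien-8-one
Product: 4 rac-(1(10)E,4E)-11-hydroxygermacra-1(10),4-dien-8-one
Conditions: SmI2 (2.2 equiv), THF/MeOH (2:1), −90 °C, 10 min; pH 7 buffer
Reagents that add atoms: none
Why: Reductive cleavage of the Cα–O bond of the α,β‑epoxy ketone by SmI2 (two single‑electron transfers through the ketyl, then protonation of the samarium enolate by MeOH) gives the tertiary β‑hydroxy ketone without dehydration; C7 is formed racemic.

Step 3
Reactants: 4 rac-(1(10)E,4E)-11-hydroxygermacra-1(10),4-dien-8-one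
Product: 5 rac-(1(10)E,4E,7S*,8R*)-germacra-1(10),4-diene-8,11-diol
Conditions: Zn(BH4)2 (1.5 equiv), Et2O, −20 °C; sat. aq. NH4Cl
Reagents that add atoms: none
Why: Chelation‑controlled (Cram‑chelate) ketone reduction, in which zinc bridges the C11 hydroxyl and the C8 carbonyl and hydride adds from the exterior face of the ring anti to C6, so the new C8–O bond is cis to the C11 side chain; the neutral conditions do not move the β,γ‑alkene into conjugation.

Step 4
Reactants: 5 rac-(1(10)E,4E,7S*,8R*)-germacra-1(10),4-diene-8,11-diol; 6 vinyl propanoate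
Product: 7 (1(10)E,4E,7S,8R)-11-hydroxygermacra-1(10),4-dien-8-yl propanoate
Conditions: Novozym 435 (immobilised Candida antarctica lipase B), vinyl propanoate (3 equiv), MTBE, 30 °C, to ca. 50% conversion; chromatography (unreacted (7R,8S)-diol removed)
Reagents that add atoms: vinyl propanoate (6), C=COC(=O)CC
Why: Lipase‑catalysed kinetic resolution by irreversible transesterification, in which the (8R) alcohol (large group the branched C7, medium group C9H2) is the fast enantiomer by the Kazlauskas rule and the tertiary C11 hydroxyl is inert, so one operation fixes the absolute configuration at C7/C8 and installs the propanoate.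

Step 5
Reactants: 7 (1(10)E,4E,7S,8R)-11-hydroxygermacra-1(10),4-dien-8-yl propanoate; 8 acetic anhydride
Product: 9 (1(10)E,4E,7S,8R)-11-acetoxygermacra-1(10),4-dien-8-yl propanoate
Conditions: Ac2O (5 equiv), DMAP (0.5 equiv), Et3N, CH2Cl2, 25 °C, 48 h
Reagents that add atoms: acetic anhydride (8), CC(=O)OC(C)=O
Why: DMAP‑catalysed (Steglich‑type) acylation of the tertiary alcohol under basic, acid‑free conditions at room temperature, which avoids acid‑triggered transannular cyclisation and thermal Cope rearrangement of the 1,5‑diene.

Step 6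
Reactants: 9 (1(10)E,4E,7S,8R)-11-acetoxygermacra-1(10),4-dien-8-yl propanoate
Product: 10 (1S,7S,8R,10S)-11-acetoxyguai-4-en-8-yl propanoate (1α-H; 10β-Me)
Conditions: 9-mesityl-3,6-di-tert-butyl-10-phenylacridinium tetrafluoroborate (5 mol%), PhSH (20 mol%), 2,6-lutidine (20 mol%), degassed 1,2-dichloroethane (0.05 M), 450 nm LEDs, 20 °C
Reagents that add atoms: none
Why: Proposed new method: the excited acridinium oxidises the homoconjugated 1,5‑diene to its radical cation, which closes transannularly between the two less substituted alkene carbons C1 and C5 (the guaiane mode, giving a tertiary C10 radical and a tertiary C4 cation, with the charge kept off C10 by the β‑acyloxy group at C8); thiophenol then transfers H to C10 from the α face (the β face is screened by the pseudo‑axial 8β‑propanoyloxy group and the 7β side chain, hence 10β‑methyl), loss of H5 to lutidine regenerates the C4=C5 alkene, and thiyl radical/thiolate close a redox‑ and proton‑neutral cycle; C1 comes out 1α‑H because the crossed ground‑state conformer (both methyls β) bonds through its inner faces, and it is corrected in step 7; the closest known reaction types are acridinium/thiol photoredox anti‑Markovnikov hydrofunctionalisation of trisubstituted alkenes, anodic alkene radical‑cation/alkene couplings and photoinduced‑electron‑transfer polyene cyclisations, and the bond formed is the C1–C5 bond of the germacrene‑to‑guaiane step of terpene biosynthesis.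

Step 7
Reactants: 10 (1S,7S,8R,10S)-11-acetoxyguai-4-en-8-yl propanoate; 11 tert-butyl hydroperoxide
Product: 14 (1R,7S,8R,10S)-11-acetoxy-3-oxoguai-4-en-8-yl propanoate, via C3 tert-butyl peroxide 12 (not isolated), via 1-epi enone 13 (not isolated)
Conditions: Rh2(C6H10NO)4 [dirhodium tetrakis(caprolactamate)] (1 mol%), 70% aq. t-BuOOH (6 equiv), K2CO3 (0.5 equiv), CH2Cl2, 25 °C; then filter, toluene, DBU (0.5 equiv), 60 °C
Reagents that add atoms: tert-butyl hydroperoxide (11), CC(C)(C)OO
Why: Radical allylic C–H oxidation (tert‑butylperoxyl abstraction, capture of the C3–C4–C5 allyl radical at its less hindered secondary terminus C3, Kornblum–DeLaMare‑type collapse of the mixed peroxide to the ketone; the five‑ring allylic CH2 reacts in preference to the hindered C6H2, as in the guaiene‑to‑rotundone oxidation), followed by DBU‑mediated γ‑deprotonation/reprotonation through the extended dienolate, which equilibrates C1 to the epimer with C2 and the C10 methyl trans (1β‑H).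

## Compound list

1 | germacrone | O=C1C/C(C)=C/CC/C(C)=C/CC1=C(C)C | starting material
2 | hydrogen peroxide | OO | starting material
3 | rac-(1(10)E,4E)-7,11-epoxygermacra-1(10),4-dien-8-one (C7 racemic) | O=C1C/C(C)=C/CC/C(C)=C/CC12OC2(C)C | intermediate
4 | rac-(1(10)E,4E)-11-hydroxygermacra-1(10),4-dien-8-one (C7 racemic) | O=C1C/C(C)=C/CC/C(C)=C/CC1C(C)(C)O | intermediate
5 | rac-(1(10)E,4E,7S*,8R*)-germacra-1(10),4-diene-8,11-diol (cis; both enantiomers) | O[C@@H]1C/C(C)=C/CC/C(C)=C/C[C@@H]1C(C)(C)O.O[C@H]1C/C(C)=C/CC/C(C)=C/C[C@H]1C(C)(C)O | intermediate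
6 | vinyl propanoate | C=COC(=O)CC | starting material
7 | (1(10)E,4E,7S,8R)-11-hydroxygermacra-1(10),4-dien-8-yl propanoate | CCC(=O)O[C@@H]1C/C(C)=C/CC/C(C)=C/C[C@@H]1C(C)(C)O | intermediate
8 | acetic anhydride | CC(=O)OC(C)=O | starting material
9 | (1(10)E,4E,7S,8R)-11-acetoxygermacra-1(10),4-dien-8-yl propanoate | CCC(=O)O[C@@H]1C/C(C)=C/CC/C(C)=C/C[C@@H]1C(C)(C)OC(C)=O | intermediate
10 | (1S,7S,8R,10S)-11-acetoxyguai-4-en-8-yl propanoate (1α-H; 10β-Me) | CCC(=O)O[C@@H]1C[C@H](C)[C@@H]2CCC(C)=C2C[C@@H]1C(C)(C)OC(C)=O | intermediate
11 | tert-butyl hydroperoxide | CC(C)(C)OO | starting material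
12 | (1S,7S,8R,10S)-11-acetoxy-3-(tert-butylperoxy)guai-4-en-8-yl propanoate (C3 epimers; not isolated) | CCC(=O)O[C@@H]1C[C@H](C)[C@@H]2CC(OOC(C)(C)C)C(C)=C2C[C@@H]1C(C)(C)OC(C)=O | intermediate
13 | (1S,7S,8R,10S)-11-acetoxy-3-oxoguai-4-en-8-yl propanoate (1-epi enone; not isolated) | CCC(=O)O[C@@H]1C[C@H](C)[C@@H]2CC(=O)C(C)=C2C[C@@H]1C(C)(C)OC(C)=O | intermediate
14 | (1R,7S,8R,10S)-11-acetoxy-3-oxoguai-4-en-8-yl propanoate | CCC(=O)O[C@@H]1C[C@H](C)[C@H]2CC(=O)C(C)=C2C[C@@H]1C(C)(C)OC(C)=O | target

## Step count and risks

Total step count: 7. Longest linear sequence: 7 (fully linear from germacrone).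

Steps most likely to fail:

**Step 6 (radical‑cation cycloisomerisation).** The C4 cation can lose H3 or H15 instead of H5, or undergo 1,2‑hydride shifts, giving alkene isomers. The face of H transfer to C10 is controlled only by the substrate. Thiyl addition to the alkenes can compete. Fallback: setting out from 9, mCPBA (CH2Cl2, NaHCO3, 0 °C) epoxidises the more electron‑rich 4,5‑alkene from its outer face to give (4R,5R,7S,8R)-11-acetoxy-4,5-epoxygermacr-1(10)-en-8-yl propanoate F1. TsOH·H2O (10 mol%, CH2Cl2, 0 °C) opens the epoxide at C5 with anti attack of C1 and loss of H1, the classical epoxide‑initiated cationic cyclisation, to give (4R,5R,7S,8R)-11-acetoxy-4-hydroxyguai-1(10)-en-8-yl propanoate F2. Hydroxyl‑directed hydrogenation with [Ir(cod)(PCy3)(py)]PF6 and H2 (CH2Cl2) delivers both hydrogens to the α face to give (1S,4R,5R,7S,8R,10S)-11-acetoxy-4-hydroxyguaian-8-yl propanoate F3. Burgess reagent (toluene, 50 °C) removes the 4α‑hydroxyl with the cis 5α‑H by syn elimination, and the sequence comes back to the route at 10.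

**Step 7 (allylic oxidation and C1 equilibration).** Peroxyl abstraction can also occur at C6 or at the tertiary C1, and the enone can over‑oxidise at C1. The position of the C1 equilibrium rests on the assumption stated above. Fallback: setting out from 10, the radical C–H abstraction is replaced by a pericyclic ene/[2,3]‑sigmatropic hydroxylation with SeO2 (cat.) and t‑BuOOH in CH2Cl2, which gives (1S,7S,8R,10S)-11-acetoxy-3-hydroxyguai-4-en-8-yl propanoate F4 as an isolable allylic alcohol. Dess–Martin periodinane (CH2Cl2, NaHCO3) oxidises it to the enone, and the sequence comes back to the route at 13, which is then equilibrated with DBU as in step 7.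

**Step 4 (lipase resolution).** The hindered carbinol in the ten‑membered ring may be acylated slowly or with low enantioselectivity. Fallback: setting out from 4, the absolute configuration is set at the reduction instead. (S)-2-methyl-CBS-oxazaborolidine (20 mol%) with BH3·SMe2 (THF, −20 °C) reduces both enantiomers of the ketone under reagent control to the (8R) carbinol. This gives the separable diastereomers (1(10)E,4E,7S,8R)-germacra-1(10),4-diene-8,11-diol F5 (cis, wanted) and (1(10)E,4E,7R,8R)-germacra-1(10),4-diene-8,11-diol F6 (trans, discarded). Chemical acylation of the cis diol with propanoic anhydride, pyridine and DMAP (cat.) at 0 °C, selective for the secondary hydroxyl, comes back to the route at 7.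

## Further compounds

F1 | step 6 | (4R,5R,7S,8R)-11-acetoxy-4,5-epoxygermacr-1(10)-en-8-yl propanoate | CCC(=O)O[C@@H]1C/C(C)=C/CC[C@@]2(C)O[C@@H]2C[C@@H]1C(C)(C)OC(C)=O
F2 | step 6 | (4R,5R,7S,8R)-11-acetoxy-4-hydroxyguai-1(10)-en-8-yl propanoate | CCC(=O)O[C@@H]1CC(C)=C2CC[C@@](C)(O)[C@@H]2C[C@@H]1C(C)(C)OC(C)=O
F3 | step 6 | (1S,4R,5R,7S,8R,10S)-11-acetoxy-4-hydroxyguaian-8-yl propanoate | CCC(=O)O[C@@H]1C[C@H](C)[C@@H]2CC[C@@](C)(O)[C@@H]2C[C@@H]1C(C)(C)OC(C)=O
F4 | step 7 | (1S,7S,8R,10S)-11-acetoxy-3-hydroxyguai-4-en-8-yl propanoate (C3 epimers) | CCC(=O)O[C@@H]1C[C@H](C)[C@@H]2CC(O)C(C)=C2C[C@@H]1C(C)(C)OC(C)=O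
F5 | step 4 | (1(10)E,4E,7S,8R)-germacra-1(10),4-diene-8,11-diol | O[C@@H]1C/C(C)=C/CC/C(C)=C/C[C@@H]1C(C)(C)O
F6 | step 4 | (1(10)E,4E,7R,8R)-germacra-1(10),4-diene-8,11-diol | O[C@@H]1C/C(C)=C/CC/C(C)=C/C[C@H]1C(C)(C)O
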